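(The data were generated by integration with made-up constants; scatter was added.)

0.00789 M h⁻¹ is the feed rate: the concentration of target at the last reading divided by its time, averaged over the earlier runs. At 15.0 h the alder, maple and birch runs hold 0.111 M, 0.120 M and 0.124 M, although their charges differ.

| setting | alder | maple | birch | flask |
|---|---|---|---|---|
| solid substrate | 0.42 M | 0.66 M | 0.30 M | 0.30 M |
| reagent | 0.39 M | 0.39 M | 0.58 M | 0.390 M |
| remark | run made earlier | run made earlier | run made earlier |  |
| time |  |  |  | 20 h |

- alder (time / h: target / %, crystals / %): 2.00: 0.6, 1.3; 6.00: 12.5, 7.1; 10.0: 17.0, 15.3; 15.0: 26.4, 23.6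
- maple (time / h: target / %, crystals / %): 4.00: 4.4, 4.0; 8.00: 8.5, 9.1; 12.0: 16.0, 12.7; 15.0: 18.2, 14.8
- birch (time / h: target / %, crystals / %): 2.00: 7.8, 1.6; 6.00: 15.5, 12.8; 10.0: 29.2, 26.4; 15.0: 41.3, 39.1

(standard deviation of a reading: 1 percentage point)

- target is meant together with its crystals
- solid, in amounts per volume of the solution: solid substrate, crystals
- the numbers in the tables scatter with a standard deviation of 1 percentage point
- at the start none of the solid substrate is in solution
- dissolved substrate means what is dissolved; the solid is not counted in it

1. amount of target and crystals together at 20 h, in percent of the solid substrate charged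
2. concentration of dissolved substrate in solution at 20 h, in percent of saturation

The bench rule follows: over the charges of these runs, target arrives at a constant rate. Solid substrate is the smaller charge, with 1.30 equivalents of reagent, so it is the limiting reagent. Its balance gives the ratio for the flask:

y ≈ feed rate × t / c(solid substrate) = 0.00789 M h⁻¹ × 20 h / 0.30 M = 52.6%

The rule stops at the latest where this ratio reaches one, since the balance allows no more target than the charge; it may stop earlier. The birch run tests the rule up to 41.3%, so the flask, at 52.6%, stands beyond the readings but below that ceiling. This reckoning gives no figure for saturation.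

The forecast gives 50% and 22% of saturation, holding that “dissolution limits the rate”.

The flask gives 50.3% and 2.35% of saturation.

    target ⇌ isomer of the product (K = 0.630, k = 1.10 h⁻¹)
    solid substrate ⇌ dissolved substrate, rate k2*(cs2 - [dissolved substrate]) while solid is left; crystals form when [dissolved substrate] > cs2 (solubility = 0.120 M, k = 0.0840 h⁻¹)
    dissolved substrate + target → side product (k = 53.0 M⁻¹ h⁻¹)
    crystals ⇌ target, rate k4*(cs4 - [target]) while solid is left; crystals form when [target] > cs4 (solubility = 5.50 mM, k = 2.30 h⁻¹)
    dissolved substrate + reagent → target (k = 14.0 M⁻¹ h⁻¹)

In the flask, the step to target gives dissolved substrate a half-life of 0.16 h at 9.97 h, shorter than the 20 h of the run. At 20.0 h it is made 1.01 times as fast as it is used up, and it stands 20 percentage points below the forecast. The flask's mean rate of target, 0.00754 M h⁻¹, lies close to the feed rate of 0.00789 M h⁻¹. For the neighbour flask with 0.75 M of solid substrate, the feed rate gives 21.0%, and that flask holds 20.1%.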